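**Numbering used below.** Ring of the target: C1 is the carbonyl between C2 (OMe) and C6 (side chain), C3 carries H, C4 is the second carbonyl, C5 carries CH3. The side chain runs from C1' (on C6) to C17'. The systematic name uses other locants (5-methoxy-2-methyl-3-alkyl).

## Analysis of the target

Target 33 is a p-benzoquinone with three different substituents: OMe on C2, CH3 on C5 and a branched C17 alkyl chain on C6. The chain is saturated and carries methyl groups on C9', C11', C13' and C15' in an all-syn (isotactic) arrangement. The descriptors 9'R, 11'R, 13'S, 15'S change in the middle only because the priorities change, not because the relative configuration does. Eight methylene groups lie between the ring and the nearest stereocentre, so ring chemistry and chain stereochemistry do not influence each other, and the ring has no stereocentre. The quinone is sensitive to reduction, nucleophiles, base and light, and its methoxy-enone half is a vinylogous ester that can hydrolyse or undergo addition–elimination, so it should be unveiled last. The first difficulty is the chain: four stereocentres defined only by methyl groups in a hydrocarbon with no functional handle, so stereoisomers formed in error can be neither separated nor easily detected. The second is regiochemistry on the ring, where three different groups must be placed without isomers. The strategy rests on the fact that the two carbon substituents sit on the adjacent carbons C5 and C6 of the C5=C6 double bond, the one without a methoxy group. Seen from the C4 carbonyl, C6 is a β-carbon and C5 an α-carbon, the pattern produced by conjugate addition followed by enolate alkylation, provided C1 is masked.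

## Retrosynthetic reasoning

**33 from 32.** The quinone is formed in the last operation. The C1 carbonyl is traced back to an aryl methyl ether, so the precursor is the p-methoxyphenol 32, and the forward reaction is an oxidative demethylation with a hypervalent iodine oxidant in an aqueous medium. This keeps C1 masked to the end and makes the penultimate compound an air-stable arene.

**32 from 31.** Phenol 32 is cyclohexenone 31 minus one ketal methoxy group and one ring hydrogen. Forward, anhydrous acid ionises the dimethyl ketal, the proton on the chain-bearing carbon is lost and the dienone tautomerises to the phenol. Elimination under anhydrous conditions is preferred to aqueous hydrolysis of the ketal. In an aqueous medium, ketal hydrolysis, this same elimination and cleavage of the methoxy enone would compete; without it only the elimination is open. Both ring stereocentres of 31 disappear, so 31 may be a mixture of isomers.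

**31 from 25, 23 and 26 (key disconnection).** The bonds C6–C1' and C5–CH3 are cut together. The ring piece is the quinone monoketal 25, in which the future C1 is a dimethyl ketal and the future C4 is the only free carbonyl. The chain is used as the organocopper reagent 28, made from bromide 23 through Grignard reagent 27, and the methyl group comes from iodomethane 26. Cutting here uses the chain as a simple primary alkyl halide and the ring as a one-step derivative of a cheap phenol. The methoxy group of 25 decides which β-carbon is attacked, so no regiochemical control element has to be built in. Forward, the reaction must add the chain to the unsubstituted β-carbon, trap the enolate as silyl ether 29, release it as lithium dienolate 30 and methylate it once on carbon.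

**25 from 24.** The monoketal arises by oxidative dearomatisation of phenol 24 in the alcohol that supplies the second ketal methoxy group. The para carbon already carries one methoxy group, which fixes the site of attack.

**23 from 22, and 22 from 18 and 20.** The C6'–C7' bond is cut. This separates the stereochemically valuable C7'–C17' part (tosylate 18) from a cheap six-carbon piece (silyl ether 20, used as Grignard reagent 21). The reacting carbon C7' is two carbons away from the nearest stereocentre, so the coupling is neither hindered nor able to epimerise anything. The silyl ether of 22 is exchanged directly for bromide to give 23.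

**18 from 17, and 17 from 16.** Routine functional-group changes: sulfonylation of alcohol 17, which comes from hydride reduction of thioester 16.

**16 back to 3.** Each stereocentre is traced to a β-C–CH3 bond made by catalytic asymmetric conjugate addition of methylmagnesium bromide 4 to an (E)-enethioate (15, 12, 9 and 3 in turn). Each enethioate is traced to the aldehyde one cycle earlier (14, 11, 6) by olefination with phosphonate 8, and each aldehyde to the previous thioester (13, 10, 5) by partial reduction. The chain grows from the ethyl end, so the last thioester carbon is C7', ready for the coupling. A chiral catalyst sets every centre independently of the substrate, and using the same ligand enantiomer in all four cycles gives the isotactic array.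

**Starting materials.** Enethioate 3 comes from acid 1 and thiol 2, phosphonate 8 from acid 7 and thiol 2, and silyl ether 20 from bromo alcohol 19.

## Alternatives that were turned down

**Alternative 1:** The C9'–C15' segment is read as a meso 1,3-dimethyl core (C11', C13') with one more methyl-bearing carbon at each end, and the C9'–CH3 and C15'–CH3 bonds are cut together.
- Forward key step: lithium dimethylcuprate A3, with a chlorosilane additive, adds to both enoate ends of 1-tert-butyl 11-methyl (2E,5S,7R,9E)-5,7-dimethylundeca-2,9-dienedioate A2. Each new centre is induced 1,3-syn by the nearest methyl-bearing carbon, giving the tetramethyl diester A1.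
- For it: two of the four stereocentres come from one operation with an achiral, inexpensive reagent. Only one event (desymmetrisation of the meso core) sets absolute configuration. The two different esters already mark the unequal chain ends.
- Against it: the induction is substrate control through a conformational preference, which is weaker and less predictable than catalyst control, and an error at either end gives inseparable diastereomers of A1. Because the esters differ, A2 needs two separate olefinations after desymmetrisation. After the key step the methyl ester end must be reduced down to the C17' methyl group and the other end turned into a C7' electrophile. The count to bromide 23 is estimated at no fewer than the 17 steps of the chosen sequence.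
- Comparison: this alternative competes with steps 1 to 12, not with the ring chemistry, which would still be needed. It is stronger in the number of stereo-determining operations. The chosen route offers catalyst control at every centre and keeps the uncertain chemistry in one late step whose outcome is read from the ring substitution pattern.

**Alternative 2:** The whole stereo-tetrad and the ethyl terminus are cut into diethylzinc A5 and four molecules of propene A6.
- Forward key step: repeated 1,2-insertion of A6 at an enantiopure ethylene-bridged bis(tetrahydroindenyl)zirconium dichloride, (EBTHI)ZrCl2, activated by methylaluminoxane, (MeAlO)n, with chain transfer to zinc. Aerobic oxidation of the carbon–zinc bonds then gives (2S,4S,6S,8S)-2,4,6,8-tetramethyldecan-1-ol A4.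
- For it: on step economy this is far stronger than the chosen route, since one catalytic operation from two commodity chemicals replaces twelve steps.
- Against it: chain growth is statistical, so the tetramer A4 is one member of a distribution of oligomers that must be separated. The first insertion, into a metal–ethyl bond, lacks the branched chain end that helps face selection, so C15' would be the weakest centre. Errors in four successive insertions multiply and the stereoisomers cannot be removed. Regio-errors and β-hydride elimination add further impurities. As a preparative route to one discrete, stereodefined oligomer it goes beyond established carbometalation chemistry, which adds one methyl-bearing centre per operation.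
- Comparison: the chosen route is much longer but gives isolable intermediates with individually set centres, and places the risk in step 19 instead of at the source of all stereochemistry.

**Alternative 3:** The quinone ring itself is cut at C1–C6 and C4–C5 into a four-carbon and a two-carbon piece.
- Forward key step: the alkenyllithium made by halogen–lithium exchange (t-BuLi) from (12R,14R,16S,18S)-3-bromo-12,14,16,18-tetramethylicos-2-ene A9 adds to the ketone-like carbonyl of 3-methoxycyclobut-3-ene-1,2-dione A8. Heating the adduct causes 4π ring opening to a vinylketene and 6π electrocyclisation to hydroquinone A7, which is then oxidised.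
- For it: the ring is assembled with every substituent in a position fixed by connectivity. On regiochemical certainty this is stronger than the chosen key step, and there is no enolate alkylation and no question of which β-carbon reacts.
- Against it: A9 is a trisubstituted bromoalkene that needs several extra steps on the finished chain. The exchange uses two equivalents of t-BuLi on the most valuable fragment. A8 is not a commodity and is sensitive. The hydroxycyclobutenone adduct is labile before thermolysis.
- Comparison: the chosen route gives up some regiochemical certainty but uses the chain as a plain primary bromide, a ring precursor made in one step, and only three steps after the chain is complete.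

Key step: step 19

**Assumption.** The CuBr complex of (S)-1-[(Rp)-2-(diphenylphosphino)ferrocenyl]ethyldicyclohexylphosphine is taken to deliver methyl to the face of an (E)-S-ethyl enethioate that gives the 3S adduct when the β-substituent is a primary alkyl group. If the sense is the opposite, the enantiomeric ligand is used in all four additions and nothing else changes.

## Route

**Step 1**
Reactants: 1 (E)-pent-2-enoic acid; 2 ethanethiol
Product: 3 S-ethyl (2E)-pent-2-enethioate
Conditions: DCC, DMAP (cat.), CH2Cl2, 0 °C to rt
Reagents that add atoms: ethanethiol (2), CCS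
Why: Carbodiimide (Steglich-type) thioesterification; at 0 °C the thiol is acylated by the activated acid faster than it adds to the enoate, and the E double bond is retained.

**Step 2**
Reactants: 3 S-ethyl (2E)-pent-2-enethioate; 4 methylmagnesium bromide
Product: 5 S-ethyl (3S)-3-methylpentanethioate
Conditions: MeMgBr (1.2 equiv), CuBr·SMe2 (1 mol %), (S)-1-[(Rp)-2-(diphenylphosphino)ferrocenyl]ethyldicyclohexylphosphine (1.2 mol %), t-BuOMe, −75 °C, slow addition of 3; then MeOH, aq. NH4Cl
Reagents that add atoms: methylmagnesium bromide (4), C[Mg]Br
Why: Copper-catalysed asymmetric conjugate addition of a Grignard reagent to an enethioate; the thioester is reactive enough for 1,4-addition to outrun 1,2-addition at low temperature, and the chiral copper–diphosphine complex selects the alkene face so that C3 (later C15') should form as S.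

**Step 3**
Reactants: 5 S-ethyl (3S)-3-methylpentanethioate
Product: 6 (3S)-3-methylpentanal
Conditions: i-Bu2AlH (1.1 equiv), CH2Cl2, −65 °C; then aq. potassium sodium tartrate; used as a dried solution
Reagents that add atoms: none
Why: Partial reduction of a thioester; the aluminium hemithioacetal survives at low temperature and collapses to the aldehyde only on work-up, so over-reduction is avoided, and the β-stereocentre cannot epimerise; the volatile aldehyde is not concentrated to dryness.

**Step 4**
Reactants: 7 2-(diethoxyphosphoryl)acetic acid; 2 ethanethiol
Product: 8 S-ethyl 2-(diethoxyphosphoryl)ethanethioate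
Conditions: DCC, DMAP (cat.), CH2Cl2, 0 °C to rt
Reagents that add atoms: ethanethiol (2), CCS
Why: The same Steglich-type thioesterification gives the olefination reagent for all three homologations in one step from a commercial acid.

**Step 5**
Reactants: 6 (3S)-3-methylpentanal; 8 S-ethyl 2-(diethoxyphosphoryl)ethanethioate
Product: 9 S-ethyl (2E,5S)-5-methylhept-2-enethioate
Conditions: 8, n-BuLi, THF, −78 to 0 °C; then 6, 0 °C to rt
Reagents that add atoms: S-ethyl 2-(diethoxyphosphoryl)ethanethioate (8), CCOP(=O)(CC(=O)SCC)OCC
Why: Horner–Wadsworth–Emmons olefination with a stabilised phosphonate anion should give the E enethioate; any Z isomer is removed by chromatography because it would give the epimer in the next addition.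

**Step 6**
Reactants: 9 S-ethyl (2E,5S)-5-methylhept-2-enethioate; 4 methylmagnesium bromide
Product: 10 S-ethyl (3S,5S)-3,5-dimethylheptanethioate
Conditions: MeMgBr (1.2 equiv), CuBr·SMe2 (1 mol %), (S)-1-[(Rp)-2-(diphenylphosphino)ferrocenyl]ethyldicyclohexylphosphine (1.2 mol %), t-BuOMe, −75 °C, slow addition of 9; then MeOH, aq. NH4Cl
Reagents that add atoms: methylmagnesium bromide (4), C[Mg]Br
Why: Second copper-catalysed asymmetric conjugate addition; the catalyst overrides the weak bias of the remote C5 centre, and the same ligand enantiomer as in step 2 places the new methyl group syn to the existing one (C3 S, later C13').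

**Step 7**
Reactants: 10 S-ethyl (3S,5S)-3,5-dimethylheptanethioate
Product: 11 (3S,5S)-3,5-dimethylheptanal
Conditions: i-Bu2AlH (1.1 equiv), CH2Cl2, −65 °C; then aq. potassium sodium tartrate
Reagents that add atoms: none
Why: Partial thioester reduction as in step 3; neither stereocentre is α to the carbonyl group.

**Step 8**
Reactants: 11 (3S,5S)-3,5-dimethylheptanal; 8 S-ethyl 2-(diethoxyphosphoryl)ethanethioate
Product: 12 S-ethyl (2E,5S,7S)-5,7-dimethylnon-2-enethioate
Conditions: 8, n-BuLi, THF, −78 to 0 °C; then 11, 0 °C to rt
Reagents that add atoms: S-ethyl 2-(diethoxyphosphoryl)ethanethioate (8), CCOP(=O)(CC(=O)SCC)OCC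
Why: E-selective Horner–Wadsworth–Emmons olefination as in step 5.

**Step 9**
Reactants: 12 S-ethyl (2E,5S,7S)-5,7-dimethylnon-2-enethioate; 4 methylmagnesium bromide
Product: 13 S-ethyl (3S,5S,7S)-3,5,7-trimethylnonanethioate
Conditions: MeMgBr (1.2 equiv), CuBr·SMe2 (1 mol %), (S)-1-[(Rp)-2-(diphenylphosphino)ferrocenyl]ethyldicyclohexylphosphine (1.2 mol %), t-BuOMe, −75 °C, slow addition of 12; then MeOH, aq. NH4Cl
Reagents that add atoms: methylmagnesium bromide (4), C[Mg]Br
Why: Third catalyst-controlled conjugate addition; the syn,syn array is the matched case for this ligand, and the new C3 (later C11') forms with the same facial sense as before.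

**Step 10**
Reactants: 13 S-ethyl (3S,5S,7S)-3,5,7-trimethylnonanethioate
Product: 14 (3S,5S,7S)-3,5,7-trimethylnonanal
Conditions: i-Bu2AlH (1.1 equiv), CH2Cl2, −65 °C; then aq. potassium sodium tartrate
Reagents that add atoms: none
Why: Partial thioester reduction as in step 3.

**Step 11**
Reactants: 14 (3S,5S,7S)-3,5,7-trimethylnonanal; 8 S-ethyl 2-(diethoxyphosphoryl)ethanethioate
Product: 15 S-ethyl (2E,5S,7S,9S)-5,7,9-trimethylundec-2-enethioate
Conditions: 8, n-BuLi, THF, −78 to 0 °C; then 14, 0 °C to rt
Reagents that add atoms: S-ethyl 2-(diethoxyphosphoryl)ethanethioate (8), CCOP(=O)(CC(=O)SCC)OCC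
Why: E-selective Horner–Wadsworth–Emmons olefination as in step 5.

**Step 12**
Reactants: 15 S-ethyl (2E,5S,7S,9S)-5,7,9-trimethylundec-2-enethioate; 4 methylmagnesium bromide
Product: 16 S-ethyl (3S,5S,7S,9S)-3,5,7,9-tetramethylundecanethioate
Conditions: MeMgBr (1.2 equiv), CuBr·SMe2 (1 mol %), (S)-1-[(Rp)-2-(diphenylphosphino)ferrocenyl]ethyldicyclohexylphosphine (1.2 mol %), t-BuOMe, −75 °C, slow addition of 15; then MeOH, aq. NH4Cl
Reagents that add atoms: methylmagnesium bromide (4), C[Mg]Br
Why: Fourth catalyst-controlled conjugate addition completes the isotactic tetrad; the new C3 becomes C9' and the thioester carbon becomes C7'.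

**Step 13**
Reactants: 16 S-ethyl (3S,5S,7S,9S)-3,5,7,9-tetramethylundecanethioate
Product: 17 (3S,5S,7S,9S)-3,5,7,9-tetramethylundecan-1-ol
Conditions: LiAlH4, Et2O, 0 °C
Reagents that add atoms: none
Why: Hydride reduction of a thioester to the primary alcohol; no stereocentre is adjacent to the reacting carbon.

**Step 14**
Reactants: 17 (3S,5S,7S,9S)-3,5,7,9-tetramethylundecan-1-ol
Product: 18 (3S,5S,7S,9S)-3,5,7,9-tetramethylundecyl 4-methylbenzenesulfonate
Conditions: TsCl, Et3N, DMAP (cat.), CH2Cl2, 0 °C to rt
Reagents that add atoms: 4-methylbenzenesulfonyl chloride, Cc1ccc(cc1)S(=O)(=O)Cl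
Why: Sulfonylation of an unhindered primary alcohol gives the electrophile for the sp3–sp3 coupling.

**Step 15**
Reactants: 19 6-bromohexan-1-ol
Product: 20 [(6-bromohexyl)oxy](tert-butyl)dimethylsilane
Conditions: TBSCl, imidazole, CH2Cl2, rt
Reagents that add atoms: tert-butylchlorodimethylsilane, CC(C)(C)[Si](C)(C)Cl
Why: Silylation masks the hydroxyl group so that the bromide can be converted into a Grignard reagent.

**Step 16**
Reactants: 20 [(6-bromohexyl)oxy](tert-butyl)dimethylsilane; 18 (3S,5S,7S,9S)-3,5,7,9-tetramethylundecyl 4-methylbenzenesulfonate
Product: 22 tert-butyl(dimethyl){[(9R,11R,13S,15S)-9,11,13,15-tetramethylheptadecyl]oxy}silane, via silyloxyhexylmagnesium bromide 21 (not isolated)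
Conditions: 20, Mg, THF, 40 °C; then 18, Li2CuCl4 (5 mol %), THF, −78 °C to rt
Reagents that add atoms: bromide 20 as its Grignard reagent 21, CC(C)(C)[Si](C)(C)OCCCCCC[Mg]Br
Why: Copper-catalysed coupling of a primary Grignard reagent with a primary tosylate (Kochi-type, Li2CuCl4); the alkylcuprate formed in the flask displaces the sulfonate by SN2 at C7', two carbons from the nearest stereocentre, forming C6'–C7'.

**Step 17**
Reactants: 22 tert-butyl(dimethyl){[(9R,11R,13S,15S)-9,11,13,15-tetramethylheptadecyl]oxy}silane
Product: 23 (9R,11R,13S,15S)-1-bromo-9,11,13,15-tetramethylheptadecane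
Conditions: Ph3PBr2, CH2Cl2, rt
Reagents that add atoms: dibromotriphenylphosphorane, BrP(Br)(c1ccccc1)(c1ccccc1)c1ccccc1
Why: Direct conversion of a primary silyl ether into the bromide; the bromophosphonium ion activates the ether oxygen, the silyl bromide departs and bromide displaces triphenylphosphine oxide at the primary carbon (Appel-type), which saves a separate deprotection.

**Step 18**
Reactants: 24 3,4-dimethoxyphenol
Product: 25 3,4,4-trimethoxycyclohexa-2,5-dien-1-one
Conditions: PhI(OAc)2 (1.1 equiv), MeOH, 0 °C to rt; NaHCO3 work-up
Reagents that add atoms: methanol, CO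
Why: Oxidative dearomatisation of a p-methoxyphenol with trivalent iodine; methanol attacks the para carbon, which already bears a methoxy group, and gives the quinone monoketal.

**Step 19**
Reactants: 23 (9R,11R,13S,15S)-1-bromo-9,11,13,15-tetramethylheptadecane; 25 3,4,4-trimethoxycyclohexa-2,5-dien-1-one; 26 iodomethane
Product: 31 trans-3,4,4-trimethoxy-6-methyl-5-[(9R,11R,13S,15S)-9,11,13,15-tetramethylheptadecyl]cyclohex-2-en-1-one, via chain Grignard reagent 27 (not isolated), via alkylcopper reagent 28 (not isolated), via silyl dienol ether 29 (not isolated), via lithium dienolate 30 (not isolated)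
Conditions: 23, Mg, THF, 40 °C; CuBr·SMe2 (1.0 equiv), THF–Me2S, −78 °C; Me3SiCl, then 25 (1.05 equiv), −78 to −40 °C; Et3N, pentane, filtration under argon, evaporation; MeLi, THF, 0 °C to rt; MeI, DMPU, −78 to 0 °C
Reagents that add atoms: iodomethane (26), CI; monoketal 25, COC1=CC(=O)C=CC1(OC)OC
Why: Grignard reagent 27 is converted completely into the monoalkylcopper 28, which with Me3SiCl complexes the only unsubstituted enone double bond of 25 and transfers its single alkyl group to the β-carbon next to the ketal, the enolate being silylated to 29; the closest known reaction type is chlorosilane-accelerated organocopper addition to quinone monoketals. MeLi cleaves the O–Si bond to give the cross-conjugated lithium dienolate 30, which MeI alkylates at the α-carbon as in the α'-alkylation of 3-alkoxycyclohexenone enolates (Stork–Danheiser type), so that C6–C1' and C5–CH3 (target numbering) are formed in one flask. No ring is closed. Selectivity between the two β-carbons is needed and is supplied by the methoxy group, which makes its own double bond a vinylogous ester and a poor acceptor. 1,2-Addition is suppressed because no free Grignard reagent remains and the other carbonyl is a ketal. Single methylation is favoured by low temperature and excess MeI, and dienolate 30 cannot expel methoxide because its charge lies only on oxygen and the α-carbon. The chain-bearing ring carbon forms without control from the remote chain centres and the methyl group should enter trans to the chain for steric reasons; both centres are erased in step 20, so neither needs control. A one-alkyl copper reagent is used so that no chain is wasted as a non-transferred ligand.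

**Step 20**
Reactants: 31 trans-3,4,4-trimethoxy-6-methyl-5-[(9R,11R,13S,15S)-9,11,13,15-tetramethylheptadecyl]cyclohex-2-en-1-one
Product: 32 4,5-dimethoxy-2-methyl-3-[(9R,11R,13S,15S)-9,11,13,15-tetramethylheptadecyl]phenol
Conditions: camphorsulfonic acid (10 mol %), CH2Cl2, 4 Å molecular sieves, rt
Reagents that add atoms: none
Why: Acid-catalysed ionisation of the dimethyl ketal (helped by enolisation of the ketone, which makes the cation an arenium ion), loss of the proton on the chain-bearing carbon and tautomerisation should give the phenol with loss of one methanol; without water neither the ketal nor the methoxy enone can hydrolyse, and both ring stereocentres disappear.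

**Step 21**
Reactants: 32 4,5-dimethoxy-2-methyl-3-[(9R,11R,13S,15S)-9,11,13,15-tetramethylheptadecyl]phenol
Product: 33 2-methoxy-5-methyl-6-[(9R,11R,13S,15S)-9,11,13,15-tetramethylheptadecyl]cyclohexa-2,5-diene-1,4-dione (target; systematic locants 5-methoxy-2-methyl-3-alkyl)
Conditions: PhI(OAc)2 (1.1 equiv), MeCN–CH2Cl2–H2O, 0 °C
Reagents that add atoms: water, O
Why: Oxidative demethylation of a p-methoxyphenol; trivalent iodine activates the phenol oxygen, water adds at the para carbon bearing the methoxy group and the hemiketal loses methanol to give the p-quinone; the saturated chain is inert and the CH2Cl2 cosolvent keeps the lipophilic substrate dissolved.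

## Compound list

1 | (E)-pent-2-enoic acid | CC/C=C/C(=O)O | starting material
2 | ethanethiol | CCS | starting material
3 | S-ethyl (2E)-pent-2-enethioate | CC/C=C/C(=O)SCC | intermediate
4 | methylmagnesium bromide | C[Mg]Br | starting material
5 | S-ethyl (3S)-3-methylpentanethioate | CC[C@H](C)CC(=O)SCC | intermediate
6 | (3S)-3-methylpentanal | CC[C@H](C)CC=O | intermediate
7 | 2-(diethoxyphosphoryl)acetic acid | CCOP(=O)(CC(=O)O)OCC | starting material
8 | S-ethyl 2-(diethoxyphosphoryl)ethanethioate | CCOP(=O)(CC(=O)SCC)OCC | intermediate
9 | S-ethyl (2E,5S)-5-methylhept-2-enethioate | CC[C@H](C)C/C=C/C(=O)SCC | intermediate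
10 | S-ethyl (3S,5S)-3,5-dimethylheptanethioate | CC[C@H](C)C[C@H](C)CC(=O)SCC | intermediate
11 | (3S,5S)-3,5-dimethylheptanal | CC[C@H](C)C[C@H](C)CC=O | intermediate
12 | S-ethyl (2E,5S,7S)-5,7-dimethylnon-2-enethioate | CC[C@H](C)C[C@H](C)C/C=C/C(=O)SCC | intermediate
13 | S-ethyl (3S,5S,7S)-3,5,7-trimethylnonanethioate | CC[C@H](C)C[C@H](C)C[C@H](C)CC(=O)SCC | intermediate
14 | (3S,5S,7S)-3,5,7-trimethylnonanal | CC[C@H](C)C[C@H](C)C[C@H](C)CC=O | intermediate
15 | S-ethyl (2E,5S,7S,9S)-5,7,9-trimethylundec-2-enethioate | CC[C@H](C)C[C@H](C)C[C@H](C)C/C=C/C(=O)SCC | intermediate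
16 | S-ethyl (3S,5S,7S,9S)-3,5,7,9-tetramethylundecanethioate | CC[C@H](C)C[C@H](C)C[C@H](C)C[C@H](C)CC(=O)SCC | intermediate
17 | (3S,5S,7S,9S)-3,5,7,9-tetramethylundecan-1-ol | CC[C@H](C)C[C@H](C)C[C@H](C)C[C@H](C)CCO | intermediate
18 | (3S,5S,7S,9S)-3,5,7,9-tetramethylundecyl 4-methylbenzenesulfonate | CC[C@H](C)C[C@H](C)C[C@H](C)C[C@H](C)CCOS(=O)(=O)c1ccc(C)cc1 | intermediate
19 | 6-bromohexan-1-ol | OCCCCCCBr | starting material
20 | [(6-bromohexyl)oxy](tert-butyl)dimethylsilane | CC(C)(C)[Si](C)(C)OCCCCCCBr | intermediate
21 | {6-[(tert-butyldimethylsilyl)oxy]hexyl}magnesium bromide | CC(C)(C)[Si](C)(C)OCCCCCC[Mg]Br | intermediate (not isolated)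
22 | tert-butyl(dimethyl){[(9R,11R,13S,15S)-9,11,13,15-tetramethylheptadecyl]oxy}silane | CC[C@H](C)C[C@H](C)C[C@H](C)C[C@H](C)CCCCCCCCO[Si](C)(C)C(C)(C)C | intermediate
23 | (9R,11R,13S,15S)-1-bromo-9,11,13,15-tetramethylheptadecane | CC[C@H](C)C[C@H](C)C[C@H](C)C[C@H](C)CCCCCCCCBr | intermediate
24 | 3,4-dimethoxyphenol | COc1ccc(O)cc1OC | starting material
25 | 3,4,4-trimethoxycyclohexa-2,5-dien-1-one | COC1=CC(=O)C=CC1(OC)OC | intermediate
26 | iodomethane | CI | starting material
27 | [(9R,11R,13S,15S)-9,11,13,15-tetramethylheptadecyl]magnesium bromide | CC[C@H](C)C[C@H](C)C[C@H](C)C[C@H](C)CCCCCCCC[Mg]Br | intermediate (not isolated)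
28 | [(9R,11R,13S,15S)-9,11,13,15-tetramethylheptadecyl]copper (as its MgBr2·SMe2 complex) | CC[C@H](C)C[C@H](C)C[C@H](C)C[C@H](C)CCCCCCCC[Cu] | intermediate (not isolated)
29 | trimethyl({4,4,5-trimethoxy-3-[(9R,11R,13S,15S)-9,11,13,15-tetramethylheptadecyl]cyclohexa-1,5-dien-1-yl}oxy)silane (ring centre undefined) | CC[C@H](C)C[C@H](C)C[C@H](C)C[C@H](C)CCCCCCCCC1C=C(O[Si](C)(C)C)C=C(OC)C1(OC)OC | intermediate (not isolated)
30 | lithium 4,4,5-trimethoxy-3-[(9R,11R,13S,15S)-9,11,13,15-tetramethylheptadecyl]cyclohexa-1,5-dien-1-olate (ring centre undefined) | CC[C@H](C)C[C@H](C)C[C@H](C)C[C@H](C)CCCCCCCCC1C=C(O[Li])C=C(OC)C1(OC)OC | intermediate (not isolated)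
31 | trans-3,4,4-trimethoxy-6-methyl-5-[(9R,11R,13S,15S)-9,11,13,15-tetramethylheptadecyl]cyclohex-2-en-1-one (ring centres transient, mixture) | CC[C@H](C)C[C@H](C)C[C@H](C)C[C@H](C)CCCCCCCCC1C(C)C(=O)C=C(OC)C1(OC)OC | intermediate
32 | 4,5-dimethoxy-2-methyl-3-[(9R,11R,13S,15S)-9,11,13,15-tetramethylheptadecyl]phenol | CC[C@H](C)C[C@H](C)C[C@H](C)C[C@H](C)CCCCCCCCc1c(C)c(O)cc(OC)c1OC | intermediate
33 | 2-methoxy-5-methyl-6-[(9R,11R,13S,15S)-9,11,13,15-tetramethylheptadecyl]cyclohexa-2,5-diene-1,4-dione | CC[C@H](C)C[C@H](C)C[C@H](C)C[C@H](C)CCCCCCCCC1=C(C)C(=O)C=C(OC)C1=O | target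

## Step count and risk

Total: 21 steps. Longest linear sequence: 18 steps (1, 2, 3, 5 to 14, 16, 17, 19, 20, 21). Steps 4, 15 and 18 prepare the phosphonate, the six-carbon piece and the monoketal.

**Step 19 (key step).**
- What may go wrong: the methylation half is the weaker one. The silyl dienol ether carries an allylic ketal and may lose methoxide under the Lewis-acidic magnesium and silicon species before it is methylated, aromatising early to a phenol that lacks the C5 methyl group. Proton exchange between dienolate and product may also leave the methylation incomplete or lead to double methylation. Electron transfer from the copper reagent to the dienone, with reductive aromatisation, is a lesser risk.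
- Fallback: put the methyl group on the ring before the chain, so that only one bond is formed and early aromatisation becomes harmless. It sets out from 24 and 23 and comes back at 31. Ortho-formylation of 24 (MgCl2, Et3N, paraformaldehyde, MeCN, reflux) should give 2-hydroxy-4,5-dimethoxybenzaldehyde F1. Hydrogenolysis (H2, Pd/C, AcOH) should give 4,5-dimethoxy-2-methylphenol F2, and PhI(OAc)2 in MeOH should give 3,4,4-trimethoxy-6-methylcyclohexa-2,5-dien-1-one F3. Copper reagent 28, made from 23 as in step 19, is added with Me3SiCl to the β-carbon of the methyl-bearing enone of F3. This should give trimethyl({4,4,5-trimethoxy-2-methyl-3-[(9R,11R,13S,15S)-9,11,13,15-tetramethylheptadecyl]cyclohexa-1,5-dien-1-yl}oxy)silane F4, and buffered fluoride (KF, AcOH, MeOH) releases ketone 31. If F4 loses methanol early, it arrives directly at 32.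

**Step 2 (and the later additions 6, 9, 12).**
- What may go wrong: incomplete face selection with the small ethyl-substituted enethioate, with the error carried through the whole chain because no later intermediate is crystalline or separable from its stereoisomers. Evaporative loss of the C6 to C8 compounds is a further risk.
- Fallback: auxiliary control with a separable diastereomer, from 1 back to 5. Acid 1 is acylated onto (R)-4-phenyloxazolidin-2-one (pivaloyl chloride, Et3N, then LiCl) to give (4R)-3-[(2E)-pent-2-enoyl]-4-phenyl-1,3-oxazolidin-2-one F5. MeMgBr with CuBr·SMe2 (THF–Me2S, −40 °C) should add anti to the phenyl group of the magnesium-chelated syn-s-cis imide and give (4R)-3-[(3S)-3-methylpentanoyl]-4-phenyl-1,3-oxazolidin-2-one F6, which is purified from its diastereomer. LiSEt (from 2 and n-BuLi, THF, 0 °C) then gives thioester 5 and returns the auxiliary.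

**Step 16.**
- What may go wrong: slow alkyl–alkyl coupling, which lets bromide displace the tosylate and lets the Grignard reagent homocouple or be reduced, wasting the eleven-carbon fragment.
- Fallback: build C6'–C7' as an alkene, from 16 and 20 back to 22. Thioester 16 is reduced (i-Bu2AlH, −65 °C) to (3S,5S,7S,9S)-3,5,7,9-tetramethylundecanal F7. Bromide 20 and PPh3 (MeCN, reflux) give {6-[(tert-butyldimethylsilyl)oxy]hexyl}triphenylphosphonium bromide F8. Wittig reaction of its ylide (NaN(SiMe3)2, THF, −78 °C) with F7 should give tert-butyl(dimethyl){[(6Z,9S,11S,13S,15S)-9,11,13,15-tetramethylheptadec-6-en-1-yl]oxy}silane F9, and hydrogenation (H2, Pd/C, EtOAc) gives 22.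

**Step 20.**
- What may go wrong: slow ionisation of a ketal whose neighbour is the electron-poor carbon of the methoxy enone, so that stronger acid is needed and begins to cleave the enol ether.
- Fallback: unmask C1 by hydrolysis, from 31 to 33. Aqueous HCl in THF hydrolyses the ketal, and the ene-dione enolises to 2-methoxy-5-methyl-6-[(9R,11R,13S,15S)-9,11,13,15-tetramethylheptadecyl]benzene-1,4-diol F10. Ag2O in Et2O then oxidises it to 33.

## Further compounds

F1 | step 19 | 2-hydroxy-4,5-dimethoxybenzaldehyde | COc1cc(O)c(C=O)cc1OC
F2 | step 19 | 4,5-dimethoxy-2-methylphenol | COc1cc(O)c(C)cc1OC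
F3 | step 19 | 3,4,4-trimethoxy-6-methylcyclohexa-2,5-dien-1-one | COC1=CC(=O)C(C)=CC1(OC)OC
F4 | step 19 | trimethyl({4,4,5-trimethoxy-2-methyl-3-[(9R,11R,13S,15S)-9,11,13,15-tetramethylheptadecyl]cyclohexa-1,5-dien-1-yl}oxy)silane | CC[C@H](C)C[C@H](C)C[C@H](C)C[C@H](C)CCCCCCCCC1C(C)=C(O[Si](C)(C)C)C=C(OC)C1(OC)OC
F5 | step 2 | (4R)-3-[(2E)-pent-2-enoyl]-4-phenyl-1,3-oxazolidin-2-one | CC/C=C/C(=O)N1[C@H](c2ccccc2)COC1=O
F6 | step 2 | (4R)-3-[(3S)-3-methylpentanoyl]-4-phenyl-1,3-oxazolidin-2-one | CC[C@H](C)CC(=O)N1[C@H](c2ccccc2)COC1=O
F7 | step 16 | (3S,5S,7S,9S)-3,5,7,9-tetramethylundecanal | CC[C@H](C)C[C@H](C)C[C@H](C)C[C@H](C)CC=O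
F8 | step 16 | {6-[(tert-butyldimethylsilyl)oxy]hexyl}triphenylphosphonium bromide | CC(C)(C)[Si](C)(C)OCCCCCC[P+](c1ccccc1)(c1ccccc1)c1ccccc1.[Br-]
F9 | step 16 | tert-butyl(dimethyl){[(6Z,9S,11S,13S,15S)-9,11,13,15-tetramethylheptadec-6-en-1-yl]oxy}silane | CC[C@H](C)C[C@H](C)C[C@H](C)C[C@H](C)C/C=C\CCCCCO[Si](C)(C)C(C)(C)C
F10 | step 20 | 2-methoxy-5-methyl-6-[(9R,11R,13S,15S)-9,11,13,15-tetramethylheptadecyl]benzene-1,4-diol | CC[C@H](C)C[C@H](C)C[C@H](C)C[C@H](C)CCCCCCCCc1c(C)c(O)cc(OC)c1O
A1 | alternative 1 | 1-tert-butyl 11-methyl (3S,5S,7R,9R)-3,5,7,9-tetramethylundecanedioate | COC(=O)C[C@H](C)C[C@H](C)C[C@H](C)C[C@H](C)CC(=O)OC(C)(C)C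
A2 | alternative 1 | 1-tert-butyl 11-methyl (2E,5S,7R,9E)-5,7-dimethylundeca-2,9-dienedioate | COC(=O)/C=C/C[C@H](C)C[C@H](C)C/C=C/C(=O)OC(C)(C)C
A3 | alternative 1 | lithium dimethylcuprate | [Li+].C[Cu-]C
A4 | alternative 2 | (2S,4S,6S,8S)-2,4,6,8-tetramethyldecan-1-ol | CC[C@H](C)C[C@H](C)C[C@H](C)C[C@H](C)CO
A5 | alternative 2 | diethylzinc | CC[Zn]CC
A6 | alternative 2 | propene | CC=C
A7 | alternative 3 | 2-methoxy-5-methyl-6-[(9R,11R,13S,15S)-9,11,13,15-tetramethylheptadecyl]benzene-1,4-diol | CC[C@H](C)C[C@H](C)C[C@H](C)C[C@H](C)CCCCCCCCc1c(C)c(O)cc(OC)c1O
A8 | alternative 3 | 3-methoxycyclobut-3-ene-1,2-dione | COC1=CC(=O)C1=O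
A9 | alternative 3 | (12R,14R,16S,18S)-3-bromo-12,14,16,18-tetramethylicos-2-ene (either alkene isomer) | CC[C@H](C)C[C@H](C)C[C@H](C)C[C@H](C)CCCCCCCCC(Br)=CC
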